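**Strategy.** Ring A is disconnected as a Robinson annulation. Its hydroxyl carbon, the CH between hydroxyl and benzylic carbons, and its ether carbon are the C=O, CH3 and OCH2 carbons of an aryloxyacetone on the ring B oxygen; the other three ring carbons and the A–D ethano bridge are an (E)-styryl vinyl ketone on ring D. The key step exploits ring A's adjacent C–OH and C–OAr carbons (the latter para to the bridge carbon): one base-mediated Michael–aldol cascade closes the 20-membered macrocycle and the carbocycle, giving a 6-aryloxy-3-styrylcyclohexenone that is a double-bond isomer of the ring A phenol. The precursor is the open B–C bibenzyl/C–D diaryl ether chain carrying both partners, ring D phenol benzylated.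

Key step: step 8

Remark: 1 is taken as the bought phosphonium salt (otherwise one operation from 4-bromobenzyl bromide and PPh3). The target has no stereocentre; 15, 16, 17, F4 and F6 are racemic (one enantiomer drawn), and 3 and F3 are E/Z mixtures.

**Step 1**
Reactants: 1 (4-bromobenzyl)triphenylphosphonium bromide; 2 3-hydroxybenzaldehyde
Product: 3 3-[2-(4-bromophenyl)ethenyl]phenol (E/Z mixture)
Conditions: KOt-Bu (2.3 equiv), THF, 0 °C to rt
Reagents that add atoms: none
Why: Wittig olefination by the semistabilised benzylic ylide; the second equivalent of base only holds the phenol as its phenoxide, and the alkene geometry is irrelevant because step 2 saturates it.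

**Step 2**
Reactants: 3 3-[2-(4-bromophenyl)ethenyl]phenol
Product: 4 3-[2-(4-bromophenyl)ethyl]phenol
Conditions: TsNHNH2 (5 equiv), NaOAc (5 equiv), THF/H2O, reflux
Reagents that add atoms: none
Why: Diimide reduction adds hydrogen syn to the stilbene C=C and leaves the aryl C–Br bond intact, which catalytic hydrogenation could cleave.

**Step 3**
Reactants: 4 3-[2-(4-bromophenyl)ethyl]phenol; 5 chloroacetone
Product: 6 1-{3-[2-(4-bromophenyl)ethyl]phenoxy}propan-2-one
Conditions: K2CO3, KI (cat.), acetone, reflux
Reagents that add atoms: none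
Why: Williamson ether synthesis with Finkelstein assistance on an activated alpha-halo ketone; capping the ring B oxygen here also means that only one phenol is present in the later copper coupling.

**Step 4**
Reactants: 6 1-{3-[2-(4-bromophenyl)ethyl]phenoxy}propan-2-one
Product: 7 1-bromo-4-{2-[3-(2,2-dimethoxypropoxy)phenyl]ethyl}benzene
Conditions: HC(OMe)3, MeOH, TsOH·H2O (cat.), rt to 40 °C; Et3N quench
Reagents that add atoms: trimethyl orthoformate COC(OC)OC
Why: Acid-catalysed ketalisation driven by the orthoformate; the ketone must be masked against the carbonate base, the phosphonate anion and the Grignard reagent, and the dimethyl ketal is chosen because it can be removed with very mild acid.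

**Step 5**
Reactants: 7 1-bromo-4-{2-[3-(2,2-dimethoxypropoxy)phenyl]ethyl}benzene; 8 4-(benzyloxy)-3-hydroxybenzaldehyde
Product: 9 4-(benzyloxy)-3-(4-{2-[3-(2,2-dimethoxypropoxy)phenyl]ethyl}phenoxy)benzaldehyde
Conditions: CuI (10 mol %), N,N-dimethylglycine hydrochloride (30 mol %), Cs2CO3, 1,4-dioxane, 100 °C, Ar
Reagents that add atoms: none
Why: Ligand-accelerated Ullmann diaryl ether synthesis; 8 is the only phenol in the flask, so no oligomeric ethers can form, and aldehyde, ketal and benzyl ether tolerate the carbonate base.

**Step 6**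
Reactants: 9 4-(benzyloxy)-3-(4-{2-[3-(2,2-dimethoxypropoxy)phenyl]ethyl}phenoxy)benzaldehyde; 10 diethyl {2-[methoxy(methyl)amino]-2-oxoethyl}phosphonate
Product: 11 (2E)-3-[4-(benzyloxy)-3-(4-{2-[3-(2,2-dimethoxypropoxy)phenyl]ethyl}phenoxy)phenyl]-N-methoxy-N-methylprop-2-enamide
Conditions: NaH, THF, 0 °C to rt
Reagents that add atoms: none
Why: Horner–Wadsworth–Emmons olefination with a stabilised phosphonate anion should give the (E)-enamide selectively; the ketal and ethers are inert.

**Step 7**
Reactants: 11 (2E)-enamide from step 6; 12 vinylmagnesium bromide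
Product: 14 (1E)-1-[4-(benzyloxy)-3-(4-{2-[3-(2-oxopropoxy)phenyl]ethyl}phenoxy)phenyl]penta-1,4-dien-3-one, via ketal dienone 13 (not isolated)
Conditions: CH2=CHMgBr (1.5 equiv), THF, −20 to 0 °C; then poured into cold 1 M aq. HCl/THF, 0 °C to rt, phases separated while acidic; BHT (trace), used at once
Reagents that add atoms: water O
Why: Weinreb ketone synthesis, in which the chelated tetrahedral adduct prevents over-addition and releases the vinyl ketone only in the acidic quench; there the liberated amine is protonated and cannot add to the enone, and the dimethyl ketal is hydrolysed in the same flask, so the doubly reactive precursor never meets base before step 8.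

**Step 8**
Reactants: 14 (1E)-1-[4-(benzyloxy)-3-(4-{2-[3-(2-oxopropoxy)phenyl]ethyl}phenoxy)phenyl]penta-1,4-dien-3-one
Product: 17 racemic macrocyclic 6-aryloxy-3-[(E)-styryl]cyclohex-2-enone (C6 bears the ring B oxygen; C3 bears the CH=CH link to ring D; ring D phenol as benzyl ether), via macrocyclic diketone 15 (not isolated), via ketol 16 (not isolated)
Conditions: KOt-Bu (0.5 equiv), t-BuOH/THF 1:1, 40 °C, 14 added by syringe pump over 12 h to 1 mM final concentration, then 60 °C; Ar
Reagents that add atoms: none
Why: Proposed new method: under equilibrating base the aryloxyacetone is deprotonated mainly at the oxygen-bearing CH2, which the alpha-aryloxy group makes the more acidic site by several pK units, and this enolate adds 1,4 to the unsubstituted vinyl terminus of the cross-conjugated dienone, closing the 20-membered ring in a 20-endo-trig Michael addition that pseudo-dilution and the stiff aryl panels of the chain favour over oligomerisation. In the 1,5-diketone 15 only the methyl enolate can reach a carbonyl through an unstrained transition state, so it attacks the enone C=O in a 6-(enolendo)-exo-trig aldol to ketol 16, and E1cB loss of water gives the linearly conjugated dienone 17. The closest known reaction type is the intermolecular Robinson annulation of alpha-alkoxy and alpha-aryloxy ketones with vinyl ketones or chalcones, which shows the same donor regiochemistry; running it within one molecule to close a macrocycle is the new element. The stereocentre at the aryloxy-bearing ring carbon is formed without any controlling element and is therefore racemic, which does not matter because it becomes an sp2 carbon of ring A in step 9. The step needs donor selectivity (OCH2 over CH3, secured by the alpha oxygen under thermodynamic enolate control) and acceptor selectivity (vinyl over styryl terminus, secured by the absent beta substituent and by the aryl conjugation that attack at the styryl carbon would destroy).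

**Step 9**
Reactants: 17 racemic macrocyclic 6-aryloxy-3-[(E)-styryl]cyclohex-2-enone
Product: 18 O-benzyl macrocycle (the target with the ring D hydroxyl as benzyl ether)
Conditions: RhCl3·3H2O (10 mol %), EtOH/toluene 4:1, 90 °C, sealed tube, Ar
Reagents that add atoms: none
Why: Isoaromatisation, in which a rhodium hydride formed from the salt and ethanol moves the exocyclic styryl C=C into the ring by hydrometallation/beta-hydride elimination at the diene termini and the resulting cyclohexadienone tautomerises irreversibly to the phenol; this is the metal-catalysed double-bond shift known for alkylidene and alkenyl cyclohexenones, it needs neither oxidant nor reductant, and it erases the racemic centre.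

**Step 10**
Reactants: 18 O-benzyl macrocycle
Product: 19 target macrocyclic bis(bibenzyl) diphenol (CNP0329842.0)
Conditions: H2 (1 atm), 10% Pd/C, EtOAc/EtOH, rt
Reagents that add atoms: none
Why: Hydrogenolysis of the benzyl aryl ether; the substrate now holds only arenes, diaryl ethers and saturated bridges, none of which reacts under these conditions.

**Compound list**
1 | (4-bromobenzyl)triphenylphosphonium bromide | Brc1ccc(C[P+](c2ccccc2)(c2ccccc2)c2ccccc2)cc1.[Br-] | starting material
2 | 3-hydroxybenzaldehyde | O=Cc1cccc(O)c1 | starting material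
3 | 3-[2-(4-bromophenyl)ethenyl]phenol (E/Z mixture) | Oc1cccc(C=Cc2ccc(Br)cc2)c1 | intermediate
4 | 3-[2-(4-bromophenyl)ethyl]phenol | Oc1cccc(CCc2ccc(Br)cc2)c1 | intermediate
5 | chloroacetone | CC(=O)CCl | starting material
6 | 1-{3-[2-(4-bromophenyl)ethyl]phenoxy}propan-2-one | CC(=O)COc1cccc(CCc2ccc(Br)cc2)c1 | intermediate
7 | 1-bromo-4-{2-[3-(2,2-dimethoxypropoxy)phenyl]ethyl}benzene | COC(C)(OC)COc1cccc(CCc2ccc(Br)cc2)c1 | intermediate
8 | 4-(benzyloxy)-3-hydroxybenzaldehyde | O=Cc1ccc(OCc2ccccc2)c(O)c1 | starting material
9 | 4-(benzyloxy)-3-(4-{2-[3-(2,2-dimethoxypropoxy)phenyl]ethyl}phenoxy)benzaldehyde | COC(C)(OC)COc1cccc(CCc2ccc(Oc3cc(C=O)ccc3OCc3ccccc3)cc2)c1 | intermediate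
10 | diethyl {2-[methoxy(methyl)amino]-2-oxoethyl}phosphonate | CCOP(=O)(OCC)CC(=O)N(C)OC | starting material
11 | (2E)-3-[4-(benzyloxy)-3-(4-{2-[3-(2,2-dimethoxypropoxy)phenyl]ethyl}phenoxy)phenyl]-N-methoxy-N-methylprop-2-enamide | COC(C)(OC)COc1cccc(CCc2ccc(Oc3cc(/C=C/C(=O)N(C)OC)ccc3OCc3ccccc3)cc2)c1 | intermediate
12 | vinylmagnesium bromide | C=C[Mg]Br | starting material
13 | ketal dienone, (1E)-1-[4-(benzyloxy)-3-(4-{2-[3-(2,2-dimethoxypropoxy)phenyl]ethyl}phenoxy)phenyl]penta-1,4-dien-3-one (not isolated) | COC(C)(OC)COc1cccc(CCc2ccc(Oc3cc(/C=C/C(=O)C=C)ccc3OCc3ccccc3)cc2)c1 | intermediate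
14 | (1E)-1-[4-(benzyloxy)-3-(4-{2-[3-(2-oxopropoxy)phenyl]ethyl}phenoxy)phenyl]penta-1,4-dien-3-one (cyclisation precursor) | CC(=O)COc1cccc(c1)CCc1ccc(cc1)Oc1cc(ccc1OCc1ccccc1)/C=C/C(=O)C=C | intermediate
15 | macrocyclic 1,5-diketone (Michael adduct; acetyl on the carbon bearing the ring B oxygen, (E)-enone to ring D; racemic; not isolated) | CC(=O)[C@@H]1CCC(=O)/C=C/c2ccc(OCc3ccccc3)c(c2)Oc2ccc(cc2)CCc2cccc(c2)O1 | intermediate
16 | bicyclic ketol (aldol adduct; racemic, both epimers at the carbinol carbon; not isolated) | O=C1CC2(O)CC[C@@H]1Oc1cccc(c1)CCc1ccc(cc1)Oc1cc(ccc1OCc1ccccc1)/C=C/2 | intermediate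
17 | macrocyclic 6-aryloxy-3-[(E)-styryl]cyclohex-2-enone, ring D phenol as benzyl ether (racemic) | O=C1C=C2CC[C@@H]1Oc1cccc(c1)CCc1ccc(cc1)Oc1cc(ccc1OCc1ccccc1)/C=C/2 | intermediate
18 | O-benzyl macrocycle (target with ring D hydroxyl benzylated) | Oc1cc2ccc1Oc1cccc(c1)CCc1ccc(cc1)Oc1cc(ccc1OCc1ccccc1)CC2 | intermediate
19 | macrocyclic bis(bibenzyl) diphenol CNP0329842.0 | Oc1cc2ccc1Oc1cccc(c1)CCc1ccc(cc1)Oc1cc(ccc1O)CC2 | target

**Step count and risks**
Total steps: 10. Longest linear sequence: 10 steps (1 and 2 to 19).

Most likely to fail, in order: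

1. Step 8. Intermolecular Michael addition or anionic polymerisation of the vinyl ketone may outrun ring closure, or the methyl enolate may act as donor and lead to a regioisomeric ring. The fallback uses known macrocyclisation chemistry with ring A aromatic from the start. It sets out from 4: SNAr with commercially available 3-(benzyloxy)-4-fluorobenzaldehyde (K2CO3, DMF, 120 °C) should give the ring A aldehyde 3-(benzyloxy)-4-{3-[2-(4-bromophenyl)ethyl]phenoxy}benzaldehyde F1. Copper-catalysed coupling of its aryl bromide with 8 under the conditions of step 5 should give the dialdehyde 4-(benzyloxy)-3-[4-(2-{3-[2-(benzyloxy)-4-formylphenoxy]phenyl}ethyl)phenoxy]benzaldehyde F2. Intramolecular McMurry coupling (TiCl4, Zn, pyridine, THF, reflux, slow addition) should close the ring to the macrocyclic stilbene bis(benzyl ether) F3. Hydrogenation (H2, 10% Pd/C, EtOAc/EtOH) saturates the stilbene and removes both benzyl groups, so the fallback comes back to the route at 19.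

2. Step 9. The ethanol-derived rhodium hydride may reduce the dienone by transfer hydrogenation, or the double bond may stop part-way without aromatising. The fallback sets out from 17. Homogeneous hydrogenation with RhCl(PPh3)3 (H2 1 atm, toluene/EtOH, rt) should saturate only the disubstituted styryl alkene, sparing the trisubstituted ring enone and the benzyl ether, to give the racemic 6-aryloxy-3-(2-arylethyl)cyclohex-2-enone F4. Aerobic dehydrogenation (Pd(O2CCF3)2, 2-(dimethylamino)pyridine, TsOH, O2 1 atm, DMSO, 80 °C), known for turning 3-substituted cyclohexenones into meta-substituted phenols, should then return the route to 18.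

3. Step 7. The liberated amine or chloride may add to the new vinyl ketone, the vinyl ketone may polymerise during the acidic hydrolysis, or the ketal may be cleaved incompletely. The fallback sets out from 11 and avoids both the amine and strong acid. Reduction with i-Bu2AlH (THF, −78 °C) should give the enal (2E)-3-[4-(benzyloxy)-3-(4-{2-[3-(2,2-dimethoxypropoxy)phenyl]ethyl}phenoxy)phenyl]prop-2-enal F5. Addition of CH2=CHMgBr (THF, −78 °C) should give the racemic bis-allylic alcohol (1E)-1-[4-(benzyloxy)-3-(4-{2-[3-(2,2-dimethoxypropoxy)phenyl]ethyl}phenoxy)phenyl]penta-1,4-dien-3-ol F6. Oxidation with MnO2 (CH2Cl2, rt) under neutral conditions comes back to the route at 13, now isolated. A separate buffered hydrolysis (pyridinium p-toluenesulfonate, acetone/H2O, rt) then gives 14.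

**Further compounds**
F1 | step 8 | 3-(benzyloxy)-4-{3-[2-(4-bromophenyl)ethyl]phenoxy}benzaldehyde | O=Cc1ccc(Oc2cccc(CCc3ccc(Br)cc3)c2)c(OCc2ccccc2)c1
F2 | step 8 | 4-(benzyloxy)-3-[4-(2-{3-[2-(benzyloxy)-4-formylphenoxy]phenyl}ethyl)phenoxy]benzaldehyde | O=Cc1ccc(Oc2cccc(CCc3ccc(Oc4cc(C=O)ccc4OCc4ccccc4)cc3)c2)c(OCc2ccccc2)c1
F3 | step 8 | macrocyclic stilbene bis(benzyl ether) (E/Z mixture; target skeleton with CH=CH between rings A and D and both hydroxyls benzylated) | C(Oc1cc2ccc1Oc1cccc(c1)CCc1ccc(cc1)Oc1cc(ccc1OCc1ccccc1)C=C2)c1ccccc1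
F4 | step 9 | macrocyclic 6-aryloxy-3-(2-arylethyl)cyclohex-2-enone, ring D phenol as benzyl ether (racemic) | O=C1C=C2CC[C@@H]1Oc1cccc(c1)CCc1ccc(cc1)Oc1cc(ccc1OCc1ccccc1)CC2
F5 | step 7 | (2E)-3-[4-(benzyloxy)-3-(4-{2-[3-(2,2-dimethoxypropoxy)phenyl]ethyl}phenoxy)phenyl]prop-2-enal | COC(C)(OC)COc1cccc(CCc2ccc(Oc3cc(/C=C/C=O)ccc3OCc3ccccc3)cc2)c1
F6 | step 7 | (1E)-1-[4-(benzyloxy)-3-(4-{2-[3-(2,2-dimethoxypropoxy)phenyl]ethyl}phenoxy)phenyl]penta-1,4-dien-3-ol (racemic) | COC(C)(OC)COc1cccc(CCc2ccc(Oc3cc(/C=C/C(O)C=C)ccc3OCc3ccccc3)cc2)c1
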